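**Retrosynthetic overview**
1. Colpol 12 comes from its bis-TIPS ether 11 by fluoride desilylation.
2. The ring A–CH2 bond is cut to the sodium phenoxide of 3-bromo-4-methoxyphenol 9 and the Z-allylic bromide 8 (ortho-C-allylation, alkene untouched).
3. Key cut ArCH2–CH=: aldehyde 3 is used with reversed polarity (its N–H hydrazone 6 acts as a benzyl-carbanion equivalent, N2 as traceless leaving group) against the Z-alkenyl iodide 5. Both carbons are natively electrophilic.
4. The Z geometry is bought in with ethyl (Z)-3-iodoacrylate 4 and never touched afterwards.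
5. No ring is formed: both benzene rings are purchased with their Br/O pattern in place (1 and 9).

Assumption: colpol has no stereocentre, so "single enantiomer" is read as the single (Z)-alkene isomer.

**Step 1**
Reactants: 1 methyl 4-bromo-3,5-dihydroxybenzoate
Product: 2 methyl 4-bromo-3,5-bis[(triisopropylsilyl)oxy]benzoate
Conditions: TIPSCl (2.4 equiv), imidazole (5 equiv), DMAP (cat.), DMF, 40 °C
Reagents that add atoms: triisopropylsilyl chloride, CC(C)[Si](Cl)(C(C)C)C(C)C
Why: Imidazole-promoted O-silylation gives base-stable, fluoride-labile TIPS ethers whose bulk also shields the flanked C–Br bond in the later nickel step.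

**Step 2**
Reactants: 2 methyl 4-bromo-3,5-bis[(triisopropylsilyl)oxy]benzoate
Product: 3 4-bromo-3,5-bis[(triisopropylsilyl)oxy]benzaldehyde
Conditions: DIBAL-H (1.05 equiv), toluene, −78 °C; MeOH quench at −78 °C, Rochelle salt
Reagents that add atoms: none
Why: DIBAL-H partial reduction of an ester; the tetrahedral aluminium hemiacetal is stable at −78 °C and gives the aldehyde only on work-up.

**Step 3**
Reactants: 4 ethyl (Z)-3-iodoacrylate
Product: 5 (Z)-3-iodoprop-2-en-1-ol
Conditions: DIBAL-H (2.2 equiv), CH2Cl2, −78 → 0 °C; Rochelle salt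
Reagents that add atoms: none
Why: DIBAL-H 1,2-reduction of the enoate to the allylic alcohol leaves the Z C=C and the vinyl C–I bond untouched.

**Step 4 (key step)**
Reactants: 3 4-bromo-3,5-bis[(triisopropylsilyl)oxy]benzaldehyde; 5 (Z)-3-iodoprop-2-en-1-ol
Product: 7 (Z)-4-{4-bromo-3,5-bis[(triisopropylsilyl)oxy]phenyl}but-2-en-1-ol, via aldehyde N-H hydrazone 6 (not isolated)
Conditions: N2H4·H2O (1.1 equiv), THF, rt, 1 h; then 5 (1.2 equiv), Ni(cod)2 (10 mol %), PMe3 (20 mol %), K3PO4 (2.5 equiv), 4 Å MS, THF, 40 °C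
Reagents that add atoms: hydrazine monohydrate, NN.O (supplies the two N atoms of intermediate 6; they leave as N2 and none remain in 7)
Why: Proposed new method: condensation gives N–H hydrazone 6, whose aldehyde-derived carbon is turned from an electrophile into a benzyl-carbanion equivalent (Wolff–Kishner-type, N2 as traceless leaving group); Ni(0)/PMe3 inserts with retention into the Z-alkenyl C–I bond of 5, phosphate-assisted deprotonation of the Ni-bound hydrazone and loss of N2 transfer the benzyl carbon to nickel, and reductive elimination forms the C(sp3)–C(sp2) bond between two natively electrophilic carbons with the Z geometry of 5 carried over unchanged (no new stereocentre; the alkenyl–Ni intermediate is configurationally stable); the alkenyl iodide should react much faster than the aryl bromide shielded by two ortho OTIPS groups; closest known reaction type: Ni(cod)2/PMe3-catalysed denitrogenative cross-coupling of aldehyde N–H hydrazones (carbonyl umpolung, alkyl-carbanion equivalents) with aryl halides.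

**Step 5**
Reactants: 7 (Z)-4-{4-bromo-3,5-bis[(triisopropylsilyl)oxy]phenyl}but-2-en-1-ol
Product: 8 (Z)-1-bromo-4-{4-bromo-3,5-bis[(triisopropylsilyl)oxy]phenyl}but-2-ene
Conditions: CBr4 (1.2 equiv), PPh3 (1.25 equiv), CH2Cl2, −20 → 0 °C; used at once
Reagents that add atoms: carbon tetrabromide, BrC(Br)(Br)Br
Why: Appel reaction; bromide displaces the alkoxyphosphonium by SN2 at the primary carbon, so there is no allylic transposition and the Z alkene is kept at low temperature.

**Step 6**
Reactants: 8 (Z)-1-bromo-4-{4-bromo-3,5-bis[(triisopropylsilyl)oxy]phenyl}but-2-ene; 9 3-bromo-4-methoxyphenol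
Product: 11 5-bromo-2-[(Z)-4-{4-bromo-3,5-bis[(triisopropylsilyl)oxy]phenyl}but-2-en-1-yl]-4-methoxyphenol, via sodium 3-bromo-4-methoxyphenolate 10 (not isolated)
Conditions: 9 (2.5 equiv), NaH (2.4 equiv), toluene, 0 °C → rt; then 8 (1 equiv), toluene, 45 °C
Reagents that add atoms: sodium hydride, [Na+].[H-] (supplies the Na of intermediate 10; none remains in 11)
Why: Ortho-C-allylation of a sodium phenoxide in a non-polar medium: the tight ion aggregate blocks oxygen, the para position is blocked by OMe, the ortho site next to Br is hindered, and direct SN2 at CH2Br leaves the Z alkene unchanged.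

**Step 7**
Reactants: 11 5-bromo-2-[(Z)-4-{4-bromo-3,5-bis[(triisopropylsilyl)oxy]phenyl}but-2-en-1-yl]-4-methoxyphenol
Product: 12 colpol, 2-bromo-5-[(Z)-4-(4-bromo-2-hydroxy-5-methoxyphenyl)but-2-en-1-yl]benzene-1,3-diol
Conditions: TBAF (2.5 equiv), AcOH (2.5 equiv), THF, 0 °C
Reagents that add atoms: none
Why: Fluoride-mediated desilylation of the two aryl TIPS ethers under buffered conditions that touch neither the skipped Z alkene, the aryl bromides nor the methyl ether.

**Compound list**
1 | methyl 4-bromo-3,5-dihydroxybenzoate | COC(=O)c1cc(O)c(Br)c(O)c1 | starting material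
2 | methyl 4-bromo-3,5-bis[(triisopropylsilyl)oxy]benzoate | COC(=O)c1cc(O[Si](C(C)C)(C(C)C)C(C)C)c(Br)c(O[Si](C(C)C)(C(C)C)C(C)C)c1 | intermediate
3 | 4-bromo-3,5-bis[(triisopropylsilyl)oxy]benzaldehyde | O=Cc1cc(O[Si](C(C)C)(C(C)C)C(C)C)c(Br)c(O[Si](C(C)C)(C(C)C)C(C)C)c1 | intermediate
4 | ethyl (Z)-3-iodoacrylate | CCOC(=O)/C=C\I | starting material
5 | (Z)-3-iodoprop-2-en-1-ol | OC/C=C\I | intermediate
6 | (E)-{4-bromo-3,5-bis[(triisopropylsilyl)oxy]benzylidene}hydrazine (N–H hydrazone of 3, not isolated) | N/N=C/c1cc(O[Si](C(C)C)(C(C)C)C(C)C)c(Br)c(O[Si](C(C)C)(C(C)C)C(C)C)c1 | intermediate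
7 | (Z)-4-{4-bromo-3,5-bis[(triisopropylsilyl)oxy]phenyl}but-2-en-1-ol | OC/C=C\Cc1cc(O[Si](C(C)C)(C(C)C)C(C)C)c(Br)c(O[Si](C(C)C)(C(C)C)C(C)C)c1 | intermediate
8 | (Z)-1-bromo-4-{4-bromo-3,5-bis[(triisopropylsilyl)oxy]phenyl}but-2-ene | BrC/C=C\Cc1cc(O[Si](C(C)C)(C(C)C)C(C)C)c(Br)c(O[Si](C(C)C)(C(C)C)C(C)C)c1 | intermediate
9 | 3-bromo-4-methoxyphenol | COc1ccc(O)cc1Br | starting material
10 | sodium 3-bromo-4-methoxyphenolate (not isolated) | COc1ccc([O-])cc1Br.[Na+] | intermediate
11 | 5-bromo-2-[(Z)-4-{4-bromo-3,5-bis[(triisopropylsilyl)oxy]phenyl}but-2-en-1-yl]-4-methoxyphenol | COc1cc(C/C=C\Cc2cc(O[Si](C(C)C)(C(C)C)C(C)C)c(Br)c(O[Si](C(C)C)(C(C)C)C(C)C)c2)c(O)cc1Br | intermediate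
12 | colpol, 2-bromo-5-[(Z)-4-(4-bromo-2-hydroxy-5-methoxyphenyl)but-2-en-1-yl]benzene-1,3-diol | COc1cc(C/C=C\Cc2cc(O)c(Br)c(O)c2)c(O)cc1Br | target

**Total step count:** 7
**Longest linear sequence:** 6 steps (1 → 2 → 3 → 7 → 8 → 11 → 12, i.e. steps 1, 2, 4, 5, 6, 7)

**Three steps most likely to fail**

Step 4 is the main risk: the hydrazone/alkenyl-iodide coupling is an untested substrate class, nickel may insert into the aryl C–Br bond, and the partner carries a free OH. The fallback sets out from aldehyde 3 and comes back to the route at alcohol 7. NaBH4 (MeOH/THF, 0 °C) reduces 3 to {4-bromo-3,5-bis[(triisopropylsilyl)oxy]phenyl}methanol F1. SOCl2 (CH2Cl2, 0 °C) converts it into {[2-bromo-5-(chloromethyl)-1,3-phenylene]bis(oxy)}bis(triisopropylsilane) F2. Zinc dust with LiCl (THF, rt) inserts only into the benzylic C–Cl bond and gives {4-bromo-3,5-bis[(triisopropylsilyl)oxy]benzyl}zinc chloride F3. Pd(PPh3)4-catalysed Negishi coupling of this reagent with 5 at rt returns 7: the alkenyl iodide reacts far faster than the hindered aryl bromide, the Z geometry is retained, and a free hydroxyl is tolerated in fast couplings of benzylic zinc reagents.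

Step 6 is the second risk: O- versus C-alkylation, the second ortho site, SN2' attack and over-alkylation can all lower the yield. The fallback sets out from phenol 9 (bromide 8 is used as made) and comes back at the target 12. It replaces the ambident phenoxide by a site-defined aryl nucleophile. NIS (MeCN, 0 °C) iodinates 9 at the free, less hindered ortho position to give 5-bromo-2-iodo-4-methoxyphenol F4. TIPSCl/imidazole gives (5-bromo-2-iodo-4-methoxyphenoxy)triisopropylsilane F5. Iodine–magnesium exchange with i-PrMgCl·LiCl (THF, −40 °C, C–I only) gives {4-bromo-5-methoxy-2-[(triisopropylsilyl)oxy]phenyl}magnesium chloride F6. Li2CuCl4-catalysed α-selective (SN2) coupling with 8 (THF, −20 °C) gives tris-TIPS colpol F7 with the Z alkene intact. TBAF/AcOH then removes all three silyl groups and gives 12.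

Step 2 is the third risk: over-reduction to the benzyl alcohol. The fallback sets out from ester 2 and comes back at aldehyde 3. MeNH(OMe)·HCl with i-PrMgCl (THF, −20 °C) converts 2 into the Weinreb amide 4-bromo-N-methoxy-N-methyl-3,5-bis[(triisopropylsilyl)oxy]benzamide F8. Its chelated tetrahedral adduct with DIBAL-H (THF, −78 °C) cannot be reduced further and releases 3 on work-up.

**Further compounds**
F1 | step 4 | {4-bromo-3,5-bis[(triisopropylsilyl)oxy]phenyl}methanol | OCc1cc(O[Si](C(C)C)(C(C)C)C(C)C)c(Br)c(O[Si](C(C)C)(C(C)C)C(C)C)c1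
F2 | step 4 | {[2-bromo-5-(chloromethyl)-1,3-phenylene]bis(oxy)}bis(triisopropylsilane) | ClCc1cc(O[Si](C(C)C)(C(C)C)C(C)C)c(Br)c(O[Si](C(C)C)(C(C)C)C(C)C)c1
F3 | step 4 | {4-bromo-3,5-bis[(triisopropylsilyl)oxy]benzyl}zinc chloride | Cl[Zn]Cc1cc(O[Si](C(C)C)(C(C)C)C(C)C)c(Br)c(O[Si](C(C)C)(C(C)C)C(C)C)c1
F4 | step 6 | 5-bromo-2-iodo-4-methoxyphenol | COc1cc(I)c(O)cc1Br
F5 | step 6 | (5-bromo-2-iodo-4-methoxyphenoxy)triisopropylsilane | COc1cc(I)c(O[Si](C(C)C)(C(C)C)C(C)C)cc1Br
F6 | step 6 | {4-bromo-5-methoxy-2-[(triisopropylsilyl)oxy]phenyl}magnesium chloride | COc1cc([Mg]Cl)c(O[Si](C(C)C)(C(C)C)C(C)C)cc1Br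
F7 | step 6 | tris-TIPS colpol, {[2-bromo-5-[(Z)-4-{4-bromo-5-methoxy-2-[(triisopropylsilyl)oxy]phenyl}but-2-en-1-yl]-1,3-phenylene]bis(oxy)}bis(triisopropylsilane) | COc1cc(C/C=C\Cc2cc(O[Si](C(C)C)(C(C)C)C(C)C)c(Br)c(O[Si](C(C)C)(C(C)C)C(C)C)c2)c(O[Si](C(C)C)(C(C)C)C(C)C)cc1Br
F8 | step 2 | 4-bromo-N-methoxy-N-methyl-3,5-bis[(triisopropylsilyl)oxy]benzamide | CON(C)C(=O)c1cc(O[Si](C(C)C)(C(C)C)C(C)C)c(Br)c(O[Si](C(C)C)(C(C)C)C(C)C)c1
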